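## Structural features

The target is an achiral depside: two benzene rings joined by one ester, whose carbonyl carbon sits on C1' of ring B and whose oxygen sits on C4 of ring A. It has no stereocentre and no stereogenic double bond, so no stereochemical relationship has to be set or preserved. Ring A is a benzoic acid (CO2H on C1) with OMe on C2 and a pentyl chain on C6. Ring B is a benzoyl group with OMe on C2' and C4' and a propyl chain on C6'. Both rings show the alternating oxygens and terminal alkyl chain of acetate-derived resorcylates, and in both the carboxyl carbon has two ortho neighbours. The fragile groups are the aryl ester (opened by hydroxide, alkoxide or strong Lewis acid), the electron-rich free acid of ring A (protodecarboxylation in hot acid) and the methyl ethers ortho to a carbonyl (Lewis-acid demethylation). The real difficulty is threefold: the C2 and C4 oxygens of ring A must be told apart, the two carboxyl groups must be told apart, and the depside ester must join a 2,6-disubstituted benzoyl carbon to a phenol that stands para to an ester. The key step uses the fact that C1', C2', C3' and the exocyclic ester carbon are an acetoacetate unit, while C4', C5', C6' and the propyl chain are the 3-oxo ketene acetal 14. The ester can therefore be made while its acyl carbon is still an unhindered acetoacetyl group, and the hindrance is created afterwards by growing ring B around it.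

## Logic of the disconnections

18 to 17. The cut is the O–CH2Ph bond of the ring A carboxyl; no skeletal bond is touched. A free acid would not survive silylation, TiCl4 and carbonate/MeI, and benzyl is the ester group that leaves under neutral, non-nucleophilic conditions. The gain is an end game that never exposes the depside to acid or base. The demand is that 17 holds nothing else that hydrogenolysis can cleave, which is the case.

17 to 16. The cut is the O–CH3 bond on the C2' oxygen. This oxygen is the former ketone oxygen of the acetoacetate and must emerge from ring formation as a chelated phenol. The gain is that 16 is the direct product of the ring synthesis. The demand is alkylation of a hydrogen-bonded phenol with a base too weak and too non-nucleophilic to open the aryl ester.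

16 to 11 and 14. The cuts are C3'–C4' and C1'–C6'. They remove ring B and with it the two ortho groups that make the depside carbonyl unapproachable. The gain is large: a tetrasubstituted arene becomes a four-carbon dinucleophile and an acyclic 1,3-dielectrophile. The demand is correct pairing of the termini, a Lewis acid that spares aryl ester, benzyl ester and methyl ether, and an aryl ester that does not fragment before the ring closes.

11 to 9. Two O–Si bonds are cut. The 1,3-dicarbonyl unit has to be offered as a neutral equivalent of its dianion. The gain is a bench-stable β-keto ester. The demand is double enolisation, the second at the γ-methyl group, without an enolate that could expel the aryloxide.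

9 to 6 and 7. The cut is the bond between the C4 oxygen of ring A and the acetoacetyl carbonyl carbon, which is the future depside C–O bond. At this stage the acyl carbon has no ortho neighbours, and the bond can be made by addition to a ketene instead of by acyl substitution. The gain is the separation of ring A from a commercial four-carbon unit. The demand is that a phenol para to an ester traps a thermally generated ketene.

14 to 12 and 13. The cut is the C2–C3 bond of the enone, between the acyl carbon and the vinyl carbon. It follows the natural polarity, acyl chloride as electrophile and ketene acetal as nucleophile. The gain is two commercial liquids. The demand is clean monoacylation and removal of HCl without an amine base that would turn 12 into a ketene.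

6 to 5. The cut is the O–allyl bond on the C4 oxygen. A temporary mask is needed there that comes off without touching a benzyl ester, which rules out a second benzyl group. The gain is that the ester is installed once and kept. The demand is a selective palladium-catalysed allyl transfer.

5 to 4. The cut is the O–CH3 bond on the C2 oxygen. Methylation comes after the C4 oxygen is blocked. The demand is forcing alkylation of a chelated phenol.

4 to 3. The cut is the O–allyl bond again, now seen as the differentiating event. The C4 hydroxyl is free and the more acidic, and the C2 hydroxyl is tied to the ester carbonyl by a hydrogen bond. The demand is monoalkylation with one equivalent of halide.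

3 to 2. The cut is the O–benzyl bond of the ester. It is made by alkylating the carboxylate at the benzylic carbon, because the 2,6-disubstituted carboxyl resists ordinary esterification. The ester also provides the hydrogen-bond acceptor that differentiates the two phenols in the next step.

2 to 1. The cut is the C1–CO2H bond. The carboxyl carbon is added to a symmetric commercial resorcinol. The demand is carboxylation at the carbon between a hydroxyl and the pentyl group and not at the carbon between the two hydroxyls.

## Other disconnections considered

Alternative 1: The cut is the C1–C6 bond of ring A, within a linear tetraketide masked as a dioxinone.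
- Forward step: A1 (6-(2,4-dioxononyl)-2,2-dimethyl-4H-1,3-dioxin-4-one) would be treated with Et3N and then acid. C5 of the dioxinone should add to the pentyl ketone and dehydration should give A2 (7-hydroxy-2,2-dimethyl-5-pentyl-4H-1,3-benzodioxin-4-one).
- In favour: the carboxyl carbon is in place before the ring exists, so the ring A regiochemistry is fixed by connectivity. On this point it is better than step 1 of the chosen plan. The acetonide masks the acid and the C2 oxygen in one group and leaves only the C4 hydroxyl free.
- Against: the target needs the C2 oxygen and the carboxyl apart, as OMe and CO2H. Opening the benzodioxinone needs alkoxide or hydroxide, which a depside would not tolerate, so opening, methylation and re-protection must precede ester formation. That is about four further operations from A2 to 6, and A1 itself needs two C-acylations of 7.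
- Comparison: the mechanism is of the same family as the chosen key step, an enol aldol condensation followed by dehydration to an arene, and is its equal in regiocontrol. In step economy it is worse, roughly eight steps to 6 against five. It also builds the ring that can be bought as 1 and leaves the hindered ester to some other method, so it is a supplement, not a replacement.

Alternative 2: The cuts are both bonds at the depside carbonyl carbon, C1'–C(=O) and C(=O)–O.
- Forward step: A3 (2-iodo-1,5-dimethoxy-3-propylbenzene), A4 (carbon monoxide) and 6 would combine under Pd(OAc)2, Xantphos and Et3N. Oxidative addition, CO insertion to an aroyl palladium species and transfer of the aroyl group to the phenoxide would give A5 (benzyl 4-[(2,4-dimethoxy-6-propylbenzoyl)oxy]-2-methoxy-6-pentylbenzoate, identical with 17).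
- In favour: it is convergent, and the C2' methoxy group is present from the start, so neither a chelated phenol nor a late methylation arises. A3 should come in one electrophilic iodination from A6 (1,3-dimethoxy-5-propylbenzene). With A6 in hand the route would have about eight steps against eleven. In step count and convergence it is better than the chosen plan.
- Against: it meets the central problem head on. Oxidative addition into a di-ortho-substituted, electron-rich C–I bond is slow, and the aroyl palladium intermediate is flanked on both sides. Compound 6 is a weak oxygen nucleophile. Hydrodehalogenation, decarbonylation and carbonyl-free C–O coupling would compete. The known scope of aryloxycarbonylation lies with unhindered aryl halides.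
- Comparison: the chosen plan avoids the hindered acyl transfer altogether and places its uncertainty in a Lewis-acid cyclocondensation with close analogy. The alternative places it in an elementary step with little analogy for this substitution pattern, and it adds the handling of a toxic gas.

Alternative 3: The cuts are C1–C2 and C5–C6 of ring A.
- Forward step: A7 (1,1-dimethoxy-3-(trimethylsilyloxy)buta-1,3-diene) and A8 (benzyl oct-2-ynoate) would undergo a thermal Diels–Alder reaction. The adduct should aromatise by loss of methanol and desilylation to A9 (benzyl 4-hydroxy-2-methoxy-6-pentylbenzoate, identical with 6).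
- In favour: the C2 methoxy group, the free C4 hydroxyl and the benzyl ester are all built in. No protecting group is needed on ring A and 6 would come in about three steps instead of five. In oxygen differentiation and step economy for ring A it is better than the chosen plan. Its regiochemistry follows from the same polarity matching as the chosen key step (nucleophilic diene terminus to the β-carbon of the ynoate) and is its equal there.
- Against: a β-alkyl ynoate is a sluggish dienophile that should need prolonged heating well above 100 °C, and A7 is a ketene acetal that is sensitive to heat and moisture. Desilylation and decomposition of the diene would compete with cycloaddition.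
- Comparison: it does not address the depside bond, so it could only replace steps 1 to 5 and feed the same key step. Phenol alkylation chemistry from 1 is longer but each step is of high reliability, which decided the choice.

Key step: step 9

Remarks on the chemistry:
- Compounds 1, 7, 12 and 13 are taken as purchasable.
- In step 9 the enol double bond C1'=C2' lies inside the ring being formed, so the ring closure is classed as 6-(enolendo)-exo-trig and not as an enolexo closure. The enolexo reading would apply only to the ester-enolate form of the chelated dicarbonyl.
- The double-bond geometries written for 10, 11 and 15 are the expected ones. All three double bonds end in the arene, so they have no bearing on the outcome.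

## Steps

Step 1
Reactants: 1 olivetol (5-pentylbenzene-1,3-diol)
Product: 2 olivetolic acid (2,4-dihydroxy-6-pentylbenzoic acid)
Conditions: MeOMgOCO2Me (2 M in DMF, 5 equiv), 120 °C, N2; then 2 M HCl, 0 °C
Reagents that add atoms: methyl magnesium carbonate, COC(=O)O[Mg]OC
Why: Kolbe–Schmitt-type ortho-carboxylation: the magnesium phenoxide takes up CO2 at the ring carbon ortho to one oxygen and para to the other, and chelation of the product as a magnesium salicylate drives the equilibrium. The acid is set free cold to avoid decarboxylation.

Step 2
Reactants: 2 olivetolic acid
Product: 3 benzyl 2,4-dihydroxy-6-pentylbenzoate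
Conditions: BnBr (1.05 equiv), KHCO3 (1.2 equiv), DMF, 20–40 °C
Reagents that add atoms: benzyl bromide, BrCc1ccccc1
Why: Carboxylate O-alkylation (SN2 at the benzylic carbon): KHCO3 ionises only the carboxylic acid, so both phenols stay free. The crowding of the carboxyl does not matter because the new bond is made at the benzyl carbon.

Step 3
Reactants: 3 benzyl 2,4-dihydroxy-6-pentylbenzoate
Product: 4 benzyl 2-hydroxy-6-pentyl-4-(prop-2-en-1-yloxy)benzoate
Conditions: allyl bromide (1.05 equiv), K2CO3 (1.2 equiv), acetone, 20 → 50 °C
Reagents that add atoms: allyl bromide, C=CCBr
Why: Williamson etherification: the C4 hydroxyl is the more acidic and is not hydrogen-bonded, while the C2 hydroxyl is held by the ester carbonyl. One equivalent of halide should therefore alkylate the C4 oxygen only.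

Step 4
Reactants: 4 benzyl 2-hydroxy-6-pentyl-4-(prop-2-en-1-yloxy)benzoate
Product: 5 benzyl 2-methoxy-6-pentyl-4-(prop-2-en-1-yloxy)benzoate
Conditions: MeI (3 equiv), K2CO3 (2 equiv), DMF, 50 °C
Reagents that add atoms: iodomethane, CI
Why: Williamson O-methylation of the chelated phenol under more forcing conditions (dipolar aprotic solvent, excess MeI). The allyl ether and the hindered benzyl ester are inert to carbonate at this temperature.

Step 5
Reactants: 5 benzyl 2-methoxy-6-pentyl-4-(prop-2-en-1-yloxy)benzoate
Product: 6 benzyl 4-hydroxy-2-methoxy-6-pentylbenzoate
Conditions: Pd(PPh3)4 (3 mol %), morpholine (3 equiv), THF, 20 °C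
Reagents that add atoms: none
Why: Tsuji–Trost deallylation: zerovalent palladium ionises the allyl aryl ether to a π-allyl complex and the phenoxide, and morpholine takes up the allyl group irreversibly. The benzyl ester and the methyl ether are not substrates for this catalyst.

Step 6
Reactants: 6 benzyl 4-hydroxy-2-methoxy-6-pentylbenzoate; 7 2,2,6-trimethyl-4H-1,3-dioxin-4-one (1.5 equiv)
Product: 9 benzyl 2-methoxy-4-[(3-oxobutanoyl)oxy]-6-pentylbenzoate, via acetylketene 8 (not isolated)
Conditions: xylene, 140 °C, acetone distilled off
Reagents that add atoms: none
Why: Thermal retro-[4+2] cleavage of 7 releases acetone and acetylketene 8, which the phenol captures by addition across the ketene (acylketene trapping). This is an addition and not an acyl substitution, so a weakly nucleophilic phenol suffices, and the ring A ester is twisted out of conjugation by its two ortho groups, which limits the deactivation of the phenol.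

Step 7
Reactants: 9 benzyl 2-methoxy-4-[(3-oxobutanoyl)oxy]-6-pentylbenzoate
Product: 11 benzyl 4-{[(1Z)-1,3-bis(trimethylsilyloxy)buta-1,3-dien-1-yl]oxy}-2-methoxy-6-pentylbenzoate, via silyl enol ether 10 (not isolated)
Conditions: Me3SiOTf (2.3 equiv), Et3N (3 equiv), Et2O, 0 → 20 °C; ammonium salt layer removed, used crude
Reagents that add atoms: trimethylsilyl trifluoromethanesulfonate, C[Si](C)(C)OS(=O)(=O)C(F)(F)F
Why: Soft enolisation: the silyl triflate and Et3N silylate the ketone oxygen to give 10, then the ester carbonyl of 10 is silylated and Et3N removes a γ-proton to give the 1,3-bis(silyloxy)diene. No free enolate or dianion builds up, which should hold back E1cB loss of the aryloxide.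

Step 8
Reactants: 12 butanoyl chloride; 13 1,1-dimethoxyethene (2.2 equiv)
Product: 14 1,1-dimethoxyhex-1-en-3-one
Conditions: Et2O, 0 → 20 °C, slow addition of 12 to 13; distillation
Reagents that add atoms: none
Why: C-acylation of an electron-rich ketene acetal by an acid chloride, followed by loss of a proton from the dimethoxycarbenium ion. The second equivalent of 13 takes up HCl and falls apart to methyl acetate and chloromethane, so no amine base is present that could convert 12 into a ketene.

Step 9
Reactants: 11 benzyl 4-{[(1Z)-1,3-bis(trimethylsilyloxy)buta-1,3-dien-1-yl]oxy}-2-methoxy-6-pentylbenzoate; 14 1,1-dimethoxyhex-1-en-3-one (1.5 equiv)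
Product: 16 benzyl 4-[(2-hydroxy-4-methoxy-6-propylbenzoyl)oxy]-2-methoxy-6-pentylbenzoate, via open-chain vinylogous ester 15 (not isolated)
Conditions: TiCl4 (1.2 equiv), CH2Cl2, 4 Å MS, −78 → 20 °C; then 1 M HCl
Reagents that add atoms: none
Why: TiCl4 binds the ketone oxygen of 14 and makes its ketene acetal carbon a vinylogous oxocarbenium centre; the terminal CH2 of 11, the most nucleophilic carbon of the bis(silyloxy)diene, adds there (vinylogous Mukaiyama–Michael addition) and methoxide leaves, which forms C3'–C4' and gives 15 as its silyl or titanium enolate with the E geometry that holds the chain end next to the ketone. The enol carbon between the two carbonyls then attacks the TiCl4-activated propyl ketone in an intramolecular Mukaiyama aldol reaction, forming C1'–C6'. Because the enol double bond C1'=C2' lies inside the six-membered ring being formed and the C=O outside it, this closure is 6-(enolendo)-exo-trig, allowed by Baldwin's rules for enolates. Loss of water from the tertiary aldol and enolisation of the C2' carbonyl give the arene, and aromatisation makes the sequence irreversible. The closest known reaction type is the TiCl4-mediated formal (3+3) cyclocondensation of 1,3-bis(silyloxy)buta-1,3-dienes of alkyl acetoacetates with 3-oxo ketene acetals and other 1,3-dielectrophiles to give 4-methoxy-6-alkylsalicylates; the aryl ester is the only new feature. No stereocentre is formed and the Z geometry of 11 is erased. The selectivity needed is regiochemical, OMe para and propyl ortho to the ester, and polarity matching secures it: the most nucleophilic carbon meets the only carbon that carries leaving groups, the weaker central carbon is left for the ketone, and the reverse pairing would need a slower 1,2-addition of the diene terminus to the ketone. Chemoselectivity rests on the absence of any free nucleophile: the ring A benzyl ester is shielded by two ortho groups and the aryl ester oxygen stays bound in the silyl ketene acetal until the first C–C bond exists.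

Step 10
Reactants: 16 benzyl 4-[(2-hydroxy-4-methoxy-6-propylbenzoyl)oxy]-2-methoxy-6-pentylbenzoate
Product: 17 benzyl 4-[(2,4-dimethoxy-6-propylbenzoyl)oxy]-2-methoxy-6-pentylbenzoate
Conditions: MeI (5 equiv), K2CO3 (3 equiv), acetone, 56 °C
Reagents that add atoms: iodomethane, CI
Why: Williamson O-methylation of the C2' phenol, which is hydrogen-bonded to the depside carbonyl. Carbonate in acetone is not nucleophilic, and both the di-ortho-substituted depside ester and the hindered benzyl ester should resist it.

Step 11
Reactants: 17 benzyl 4-[(2,4-dimethoxy-6-propylbenzoyl)oxy]-2-methoxy-6-pentylbenzoate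
Product: 18 4-[(2,4-dimethoxy-6-propylbenzoyl)oxy]-2-methoxy-6-pentylbenzoic acid (CNP0590692.0)
Conditions: H2 (1 atm), 10% Pd/C, EtOAc, 20 °C
Reagents that add atoms: none
Why: Hydrogenolysis of the benzylic C–O bond of the ester under neutral conditions. Aryl ester, aryl methyl ethers and the arenes are not reduced at 1 atm and room temperature.

## Compound list

1 | olivetol (5-pentylbenzene-1,3-diol) | CCCCCc1cc(O)cc(O)c1 | starting material
2 | olivetolic acid (2,4-dihydroxy-6-pentylbenzoic acid) | CCCCCc1cc(O)cc(O)c1C(=O)O | intermediate
3 | benzyl 2,4-dihydroxy-6-pentylbenzoate | CCCCCc1cc(O)cc(O)c1C(=O)OCc1ccccc1 | intermediate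
4 | benzyl 2-hydroxy-6-pentyl-4-(prop-2-en-1-yloxy)benzoate | CCCCCc1cc(OCC=C)cc(O)c1C(=O)OCc1ccccc1 | intermediate
5 | benzyl 2-methoxy-6-pentyl-4-(prop-2-en-1-yloxy)benzoate | CCCCCc1cc(OCC=C)cc(OC)c1C(=O)OCc1ccccc1 | intermediate
6 | benzyl 4-hydroxy-2-methoxy-6-pentylbenzoate | CCCCCc1cc(O)cc(OC)c1C(=O)OCc1ccccc1 | intermediate
7 | 2,2,6-trimethyl-4H-1,3-dioxin-4-one | CC1=CC(=O)OC(C)(C)O1 | starting material
8 | acetylketene (but-1-ene-1,3-dione), not isolated | CC(=O)C=C=O | intermediate
9 | benzyl 2-methoxy-4-[(3-oxobutanoyl)oxy]-6-pentylbenzoate | CCCCCc1cc(OC(=O)CC(C)=O)cc(OC)c1C(=O)OCc1ccccc1 | intermediate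
10 | benzyl 2-methoxy-6-pentyl-4-{[(2E)-3-(trimethylsilyloxy)but-2-enoyl]oxy}benzoate, not isolated | CCCCCc1cc(OC(=O)/C=C(\C)O[Si](C)(C)C)cc(OC)c1C(=O)OCc1ccccc1 | intermediate
11 | benzyl 4-{[(1Z)-1,3-bis(trimethylsilyloxy)buta-1,3-dien-1-yl]oxy}-2-methoxy-6-pentylbenzoate | CCCCCc1cc(O/C(O[Si](C)(C)C)=C/C(=C)O[Si](C)(C)C)cc(OC)c1C(=O)OCc1ccccc1 | intermediate
12 | butanoyl chloride | CCCC(Cl)=O | starting material
13 | 1,1-dimethoxyethene | C=C(OC)OC | starting material
14 | 1,1-dimethoxyhex-1-en-3-one | CCCC(=O)C=C(OC)OC | intermediate
15 | benzyl 2-methoxy-4-{[(5E)-5-methoxy-3,7-dioxodec-5-enoyl]oxy}-6-pentylbenzoate, present as its silyl or titanium enolate, not isolated | CCCCCc1cc(OC(=O)CC(=O)C/C(OC)=C\C(=O)CCC)cc(OC)c1C(=O)OCc1ccccc1 | intermediate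
16 | benzyl 4-[(2-hydroxy-4-methoxy-6-propylbenzoyl)oxy]-2-methoxy-6-pentylbenzoate | CCCCCc1cc(OC(=O)c2c(CCC)cc(OC)cc2O)cc(OC)c1C(=O)OCc1ccccc1 | intermediate
17 | benzyl 4-[(2,4-dimethoxy-6-propylbenzoyl)oxy]-2-methoxy-6-pentylbenzoate | CCCCCc1cc(OC(=O)c2c(CCC)cc(OC)cc2OC)cc(OC)c1C(=O)OCc1ccccc1 | intermediate
18 | 4-[(2,4-dimethoxy-6-propylbenzoyl)oxy]-2-methoxy-6-pentylbenzoic acid | CCCCCc1cc(OC(=O)c2c(CCC)cc(OC)cc2OC)cc(OC)c1C(=O)O | target

## Step count and least certain steps

Total: 11 steps. Longest linear sequence: 10 steps (steps 1 to 7 and 9 to 11); step 8 is a one-step branch. Compound 2 is also sold; where it is bought, step 1 falls away.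

Step 9 (key step). The most likely failures are three. The silyl ketene acetal terminus may fragment under the Lewis acid with loss of the aryloxide, so that the ester is cleaved before ring B closes. The reaction may stall at the open-chain stage because ring A offers TiCl4 a chelating site (ester carbonyl and C2 methoxy) and withdraws it from 14. The diene terminus may add 1,2 to the ketone, which would lead to the regioisomeric ring. The fallback sets out from 14 and 6 and returns at 17.
- Compound 14 would be condensed under the same TiCl4 conditions with the commercial methyl-ester diene 1-methoxy-1,3-bis(trimethylsilyloxy)buta-1,3-diene (SMILES COC(O[Si](C)(C)C)=CC(=C)O[Si](C)(C)C), the established form of this cyclocondensation, to give methyl 2-hydroxy-4-methoxy-6-propylbenzoate F1.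
- Methylation (MeI, K2CO3, acetone) would give methyl 2,4-dimethoxy-6-propylbenzoate F2.
- Saponification of the hindered ester (KOH, aqueous DMSO, 90 °C) would give 2,4-dimethoxy-6-propylbenzoic acid F3.
- F3 would be joined to 6 with trifluoroacetic anhydride in toluene at 20 °C. An electron-rich 2,6-disubstituted benzoic acid passes through its mixed anhydride to an acylium ion, which is not subject to the steric bar of a tetrahedral intermediate. This gives 17 directly, and step 10 is then not needed.

Step 7. The most likely failure is E1cB fragmentation of the aryl acetoacetate to acetylketene and the phenoxide of ring A under the amine base. Incomplete silylation at the γ-methyl group and hydrolysis of the diene on handling are further risks. The fallback sets out from 7 and returns at 16 by way of 15, without ever silylating an aryl ester.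
- Compound 7 would be converted with LDA and Me3SiCl (THF, −78 °C) into its silyl dienol ether, 2,2-dimethyl-6-methylidene-4-(trimethylsilyloxy)-6H-1,3-dioxine F4.
- Vinylogous Mukaiyama addition of the exocyclic methylene of F4 to the ketene acetal carbon of 14 (catalytic Me3SiOTf, CH2Cl2, −78 °C), with loss of methoxide, would give 6-[(2E)-2-methoxy-4-oxohept-2-en-1-yl]-2,2-dimethyl-4H-1,3-dioxin-4-one F5.
- Heating F5 with 6 in toluene at 110 °C would release the acylketene, which 6 captures to give 15. Et3N at 20 °C would then close and aromatise ring B to 16.

Step 8. The most likely failure is over-reaction: further acylation of the product, or condensation of the product with a second molecule of the ketene acetal once the mixture warms. The fallback sets out from 12 and returns at 14.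
- Compound 12 would be added to 1,1-dichloroethene with AlCl3 (CH2Cl2, 0 °C) to give 1,1,1-trichlorohexan-3-one F6.
- F6 loses HCl on distillation to give 1,1-dichlorohex-1-en-3-one F7.
- Two equivalents of NaOMe in MeOH at 0 °C would replace both vinylic chlorides by addition–elimination and give 14.

Step 1. The most likely failure is carboxylation at the carbon between the two hydroxyl groups instead of next to the pentyl chain, together with decarboxylation of the product during acidic work-up. The fallback sets out from 1 and returns at 5.
- Vilsmeier–Haack formylation of 1 (POCl3, DMF, 0 → 20 °C; aqueous hydrolysis) places the carbonyl carbon para to one hydroxyl and ortho to the other and would give 2,4-dihydroxy-6-pentylbenzaldehyde F8.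
- Allylation of the C4 hydroxyl (allyl bromide, K2CO3, acetone) would give 2-hydroxy-6-pentyl-4-(prop-2-en-1-yloxy)benzaldehyde F9.
- Methylation (MeI, K2CO3, DMF) would give 2-methoxy-6-pentyl-4-(prop-2-en-1-yloxy)benzaldehyde F10.
- Pinnick oxidation (NaClO2, NaH2PO4, 2-methylbut-2-ene, t-BuOH/H2O) would give 2-methoxy-6-pentyl-4-(prop-2-en-1-yloxy)benzoic acid F11.
- Benzylation of F11 (BnBr, K2CO3, DMF) would give 5.

## Further compounds

F1 | step 9 | methyl 2-hydroxy-4-methoxy-6-propylbenzoate | CCCc1cc(OC)cc(O)c1C(=O)OC
F2 | step 9 | methyl 2,4-dimethoxy-6-propylbenzoate | CCCc1cc(OC)cc(OC)c1C(=O)OC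
F3 | step 9 | 2,4-dimethoxy-6-propylbenzoic acid | CCCc1cc(OC)cc(OC)c1C(=O)O
F4 | step 7 | 2,2-dimethyl-6-methylidene-4-(trimethylsilyloxy)-6H-1,3-dioxine | C=C1C=C(O[Si](C)(C)C)OC(C)(C)O1
F5 | step 7 | 6-[(2E)-2-methoxy-4-oxohept-2-en-1-yl]-2,2-dimethyl-4H-1,3-dioxin-4-one | CCCC(=O)/C=C(/OC)CC1=CC(=O)OC(C)(C)O1
F6 | step 8 | 1,1,1-trichlorohexan-3-one | CCCC(=O)CC(Cl)(Cl)Cl
F7 | step 8 | 1,1-dichlorohex-1-en-3-one | CCCC(=O)C=C(Cl)Cl
F8 | step 1 | 2,4-dihydroxy-6-pentylbenzaldehyde | CCCCCc1cc(O)cc(O)c1C=O
F9 | step 1 | 2-hydroxy-6-pentyl-4-(prop-2-en-1-yloxy)benzaldehyde | CCCCCc1cc(OCC=C)cc(O)c1C=O
F10 | step 1 | 2-methoxy-6-pentyl-4-(prop-2-en-1-yloxy)benzaldehyde | CCCCCc1cc(OCC=C)cc(OC)c1C=O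
F11 | step 1 | 2-methoxy-6-pentyl-4-(prop-2-en-1-yloxy)benzoic acid | CCCCCc1cc(OCC=C)cc(OC)c1C(=O)O
A1 | alternative 1 | 6-(2,4-dioxononyl)-2,2-dimethyl-4H-1,3-dioxin-4-one | CCCCCC(=O)CC(=O)CC1=CC(=O)OC(C)(C)O1
A2 | alternative 1 | 7-hydroxy-2,2-dimethyl-5-pentyl-4H-1,3-benzodioxin-4-one | CCCCCc1cc(O)cc2OC(C)(C)OC(=O)c12
A3 | alternative 2 | 2-iodo-1,5-dimethoxy-3-propylbenzene | CCCc1cc(OC)cc(OC)c1I
A4 | alternative 2 | carbon monoxide | [C-]#[O+]
A5 | alternative 2 | benzyl 4-[(2,4-dimethoxy-6-propylbenzoyl)oxy]-2-methoxy-6-pentylbenzoate | CCCCCc1cc(OC(=O)c2c(CCC)cc(OC)cc2OC)cc(OC)c1C(=O)OCc1ccccc1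
A6 | alternative 2 | 1,3-dimethoxy-5-propylbenzene | CCCc1cc(OC)cc(OC)c1
A7 | alternative 3 | 1,1-dimethoxy-3-(trimethylsilyloxy)buta-1,3-diene | C=C(O[Si](C)(C)C)C=C(OC)OC
A8 | alternative 3 | benzyl oct-2-ynoate | CCCCCC#CC(=O)OCc1ccccc1
A9 | alternative 3 | benzyl 4-hydroxy-2-methoxy-6-pentylbenzoate | CCCCCc1cc(O)cc(OC)c1C(=O)OCc1ccccc1
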